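**Retrosynthetic overview**
1. The target is 15-O-acetyl-PGA2 methyl ester (8R,12S,15S; 5Z,13E). It comes from PGE2 methyl ester by acid β-elimination of the 11-hydroxyl (creates the C10=C11 enone), then acetylation of the 15-OH.
2. PGE2 methyl ester comes from desilylation, cis-semihydrogenation of a C5–C6 alkyne, and radical removal of a C7 hydroxyl.
3. Key C7–C8 bond: intermolecular aldol addition of a cyclopentanone enolate to methyl 7-oxohept-5-ynoate. The enolate is generated by conjugate addition of the ω-chain vinylcopper (C12–C13) to (R)-4-silyloxycyclopent-2-enone.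
4. Fragments: the enone from meso cis-3,5-diacetoxycyclopentene (enzymatic desymmetrisation), the vinyl iodide from (S)-oct-1-yn-3-ol, the ynal from hex-5-ynoic acid.
5. Rings: no ring is formed; the single five-membered carbocycle is carried through from the starting cyclopentene.

Assumption: organometallic intermediates are drawn with the organic group only (Bu3P on copper omitted, cyclopentadienyl rings drawn σ-bonded); enolate 17 is drawn as the lithium enolate, CuI being returned by exchange with LiI; C7 in 18 and 19 is an epimer mixture and is left undefined.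

**Route**

Step 1
Reactants: 1 cis-3,5-diacetoxycyclopent-1-ene (meso)
Product: 2 (1R,4S)-4-hydroxycyclopent-2-en-1-yl acetate
Conditions: electric eel acetylcholinesterase, aq. NaH2PO4/Na2HPO4 buffer (pH 6.9), NaN3 (trace), rt, 24 h
Reagents that add atoms: none
Why: Enzymatic desymmetrisation (enantiotopic-group-selective ester hydrolysis) of the meso diacetate cleaves only the acetate on the S carbon, which fixes the absolute configuration of the carbon that becomes C11.

Step 2
Reactants: 2 (1R,4S)-4-hydroxycyclopent-2-en-1-yl acetate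
Product: 3 (R)-4-acetoxycyclopent-2-en-1-one
Conditions: Dess–Martin periodinane (1.2 equiv), CH2Cl2, 0 °C to rt
Reagents that add atoms: none
Why: Dess–Martin oxidation of the allylic alcohol is neutral and mild, so the acetoxy-bearing stereocentre is untouched and no β-elimination occurs.

Step 3
Reactants: 3 (R)-4-acetoxycyclopent-2-en-1-one
Product: 4 (R)-4-hydroxycyclopent-2-en-1-one
Conditions: wheat germ lipase, aq. NaH2PO4/Na2HPO4 buffer (pH 7.0), rt, 5–7 d
Reagents that add atoms: none
Why: Lipase-catalysed ester hydrolysis at neutral pH removes the acetate without the base-induced β-elimination or racemisation that chemical saponification of a β-acyloxy enone would cause.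

Step 4
Reactants: 4 (R)-4-hydroxycyclopent-2-en-1-one
Product: 5 (R)-4-(tert-butyldimethylsilyloxy)cyclopent-2-en-1-one
Conditions: TBSCl (1.2 equiv), imidazole (2 equiv), DMF, 0 °C
Reagents that add atoms: tert-butyldimethylsilyl chloride, CC(C)(C)[Si](C)(C)Cl
Why: Imidazole-promoted silyl ether formation on the secondary alcohol proceeds at oxygen with retention and gives the bulky group that later directs the conjugate addition.

Step 5
Reactants: 6 (S)-oct-1-yn-3-ol
Product: 7 (S)-3-(tert-butyldimethylsilyloxy)oct-1-yne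
Conditions: TBSCl (1.2 equiv), imidazole (2 equiv), DMF, rt
Reagents that add atoms: tert-butyldimethylsilyl chloride, CC(C)(C)[Si](C)(C)Cl
Why: Standard silyl ether protection of the propargylic alcohol; the purchased S stereocentre (future C15) is not involved.

Step 6
Reactants: 7 (S)-3-(tert-butyldimethylsilyloxy)oct-1-yne
Product: 9 (S,E)-3-(tert-butyldimethylsilyloxy)-1-iodooct-1-ene, via alkenylzirconocene chloride 8 (not isolated)
Conditions: Cp2Zr(H)Cl (1.2 equiv), THF, rt, 1 h, dark; then I2 (1.2 equiv), THF, 0 °C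
Reagents that add atoms: iodine, II
Why: Schwartz hydrozirconation adds Zr–H syn and anti-Markovnikov across the terminal alkyne and iodinolysis of the C–Zr bond occurs with retention, so only the E-vinyl iodide forms.

Step 7
Reactants: 10 hex-5-ynoic acid
Product: 12 7-hydroxyhept-5-ynoic acid, via dilithio dianion 11 (not isolated)
Conditions: n-BuLi (2.1 equiv), THF–DMPU, −78 to 0 °C; (CH2O)n (3 equiv), 0 °C to rt; then 1 M HCl
Reagents that add atoms: paraformaldehyde (reacts as formaldehyde), C=O
Why: Two equivalents of base give the carboxylate/acetylide dianion (the acetylenic C–H is far more acidic than the α-C–H of a carboxylate), and acetylide addition to formaldehyde (alkynylation) installs C7 with its oxygen.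

Step 8
Reactants: 12 7-hydroxyhept-5-ynoic acid
Product: 13 methyl 7-hydroxyhept-5-ynoate
Conditions: MeOH, H2SO4 (cat.), rt, 16 h
Reagents that add atoms: methanol, CO
Why: Fischer esterification in excess methanol converts the acid cleanly, the propargylic alcohol and alkyne being inert to catalytic acid at room temperature.

Step 9
Reactants: 13 methyl 7-hydroxyhept-5-ynoate
Product: 14 methyl 7-oxohept-5-ynoate
Conditions: Dess–Martin periodinane (1.2 equiv), CH2Cl2, 0 °C to rt; used at once
Reagents that add atoms: none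
Why: Dess–Martin oxidation takes the primary propargylic alcohol to the ynal without over-oxidation or touching the ester.

Step 10
Reactants: 9 (S,E)-3-(tert-butyldimethylsilyloxy)-1-iodooct-1-ene; 5 (R)-4-(tert-butyldimethylsilyloxy)cyclopent-2-en-1-one; 14 methyl 7-oxohept-5-ynoate
Product: 18 methyl 7-hydroxy-5,6-didehydro-PGE2 11,15-bis(TBS) ether (C7 epimers), via vinyllithium 15 (not isolated), via vinylcopper 16 (not isolated), via lithium enolate 17 (not isolated)
Conditions: 9, t-BuLi (2.0 equiv), Et2O, −78 °C; CuI (1.0 equiv), n-Bu3P (2.6 equiv), Et2O, −78 °C; 5, −78 °C, 30 min; 14 (1.1 equiv), −78 °C, 30 min; sat. aq. NH4Cl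
Reagents that add atoms: none
Why: Three-component coupling by tandem conjugate addition–intermolecular aldol addition: iodine–lithium exchange retains the E geometry, the vinylcopper adds anti to the C11 silyloxy group (sets C12), and the regiodefined enolate adds to the ynal anti to the new C12 chain (sets C8, 8,12-trans), the C7 carbinol epimers being irrelevant because C7 later becomes CH2.

Step 11
Reactants: 18 methyl 7-hydroxy-5,6-didehydro-PGE2 11,15-bis(TBS) ether (C7 epimers)
Product: 19 the 7-O-(phenoxythiocarbonyl) derivative of 18 (C7 epimers)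
Conditions: PhOC(S)Cl (1.5 equiv), pyridine (3 equiv), DMAP (cat.), CH2Cl2, 0 °C to rt
Reagents that add atoms: O-phenyl chlorothionoformate, S=C(Cl)Oc1ccccc1
Why: Nucleophile-catalysed O-thioacylation (the activation step of a Barton–McCombie deoxygenation) converts the secondary propargylic alcohol into a radical-labile thionocarbonate under conditions mild enough to keep the β-oxygenated ketone from eliminating.

Step 12
Reactants: 19 the 7-O-(phenoxythiocarbonyl) derivative of 18
Product: 20 methyl 5,6-didehydro-PGE2 11,15-bis(TBS) ether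
Conditions: Bu3SnH (2 equiv), AIBN (0.1 equiv), toluene, 80 °C, 1 h
Reagents that add atoms: none
Why: Barton–McCombie radical deoxygenation: the stannyl radical adds to the thiocarbonyl, β-scission gives the same propargylic C7 radical from either epimer, and hydrogen transfer from Bu3SnH gives the CH2 group without touching C8, the silyl ethers or the ester.

Step 13
Reactants: 20 methyl 5,6-didehydro-PGE2 11,15-bis(TBS) ether
Product: 21 PGE2 methyl ester 11,15-bis(TBS) ether
Conditions: H2 (1 atm), 5% Pd/BaSO4, quinoline, cyclohexane–benzene 1:1, rt, stopped after 1 equiv H2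
Reagents that add atoms: none
Why: Lindlar-type semihydrogenation on quinoline-poisoned palladium adds H2 syn to the alkyne only, giving the 5Z alkene and leaving the disubstituted 13E alkene and the ketone intact.

Step 14
Reactants: 21 PGE2 methyl ester 11,15-bis(TBS) ether
Product: 22 PGE2 methyl ester
Conditions: HF·pyridine, MeCN, 0 °C to rt
Reagents that add atoms: none
Why: Fluoride-driven desilylation under buffered, weakly acidic conditions frees both secondary alcohols without dehydrating the β-hydroxy ketone or epimerising C8.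

Step 15
Reactants: 22 PGE2 methyl ester
Product: 23 PGA2 methyl ester
Conditions: AcOH–H2O 9:1, 60 °C, 16 h
Reagents that add atoms: none
Why: Acid-catalysed β-elimination (dehydration of the β-hydroxy ketone through the C9 enol) gives the conjugated cyclopentenone, deliberately destroying the C11 stereocentre while C8, C12 and C15 are unaffected under non-basic conditions.

Step 16
Reactants: 23 PGA2 methyl ester
Product: 24 15-O-acetyl-PGA2 methyl ester (target)
Conditions: Ac2O (1.5 equiv), pyridine, DMAP (cat.), CH2Cl2, 0 °C to rt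
Reagents that add atoms: acetic anhydride, CC(=O)OC(C)=O
Why: DMAP-catalysed acetylation of the only free hydroxyl (allylic C15) occurs at oxygen with retention, and the mild amine base does not isomerise the enone.

**Compound list**

1 | cis-3,5-diacetoxycyclopent-1-ene (meso) | CC(=O)O[C@H]1C=C[C@@H](OC(C)=O)C1 | starting material
2 | (1R,4S)-4-hydroxycyclopent-2-en-1-yl acetate (cis) | CC(=O)O[C@H]1C=C[C@@H](O)C1 | intermediate
3 | (R)-4-acetoxycyclopent-2-en-1-one | CC(=O)O[C@H]1C=CC(=O)C1 | intermediate
4 | (R)-4-hydroxycyclopent-2-en-1-one | O[C@H]1C=CC(=O)C1 | intermediate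
5 | (R)-4-(tert-butyldimethylsilyloxy)cyclopent-2-en-1-one | CC(C)(C)[Si](C)(C)O[C@H]1C=CC(=O)C1 | intermediate
6 | (S)-oct-1-yn-3-ol | CCCCC[C@H](O)C#C | starting material
7 | (S)-3-(tert-butyldimethylsilyloxy)oct-1-yne | CCCCC[C@H](O[Si](C)(C)C(C)(C)C)C#C | intermediate
8 | chlorobis(cyclopentadienyl)[(S,E)-3-(tert-butyldimethylsilyloxy)oct-1-enyl]zirconium, formed in the flask | CCCCC[C@H](O[Si](C)(C)C(C)(C)C)/C=C/[Zr](Cl)(C1C=CC=C1)C1C=CC=C1 | intermediate
9 | (S,E)-3-(tert-butyldimethylsilyloxy)-1-iodooct-1-ene | CCCCC[C@H](O[Si](C)(C)C(C)(C)C)/C=C/I | intermediate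
10 | hex-5-ynoic acid | C#CCCCC(=O)O | starting material
11 | lithium 6-lithiohex-5-ynoate (dianion), formed in the flask | [Li]C#CCCCC(=O)O[Li] | intermediate
12 | 7-hydroxyhept-5-ynoic acid | OCC#CCCCC(=O)O | intermediate
13 | methyl 7-hydroxyhept-5-ynoate | COC(=O)CCCC#CCO | intermediate
14 | methyl 7-oxohept-5-ynoate | COC(=O)CCCC#CC=O | intermediate
15 | (S,E)-3-(tert-butyldimethylsilyloxy)oct-1-enyllithium, formed in the flask | CCCCC[C@H](O[Si](C)(C)C(C)(C)C)/C=C/[Li] | intermediate
16 | (S,E)-3-(tert-butyldimethylsilyloxy)oct-1-enylcopper as its Bu3P complex, formed in the flask | CCCCC[C@H](O[Si](C)(C)C(C)(C)C)/C=C/[Cu] | intermediate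
17 | lithium enolate (C9 O–Li, C8=C9) of the 11α-TBSO cyclopentanone carrying the (S,E)-3-TBSO-oct-1-enyl chain at C12, trans to the C11 silyloxy group; formed in the flask | CCCCC[C@H](O[Si](C)(C)C(C)(C)C)/C=C/[C@H]1[C@H](O[Si](C)(C)C(C)(C)C)CC(O[Li])=C1 | intermediate
18 | methyl (13E,15S)-11α,15-bis(tert-butyldimethylsilyloxy)-7-hydroxy-9-oxoprost-13-en-5-yn-1-oate (8,12-trans, 11,12-trans; C7 epimers) | CCCCC[C@H](O[Si](C)(C)C(C)(C)C)/C=C/[C@H]1[C@H](O[Si](C)(C)C(C)(C)C)CC(=O)[C@@H]1C(O)C#CCCCC(=O)OC | intermediate
19 | 7-O-(phenoxythiocarbonyl) derivative of 18 (C7 epimers) | CCCCC[C@H](O[Si](C)(C)C(C)(C)C)/C=C/[C@H]1[C@H](O[Si](C)(C)C(C)(C)C)CC(=O)[C@@H]1C(OC(=S)Oc2ccccc2)C#CCCCC(=O)OC | intermediate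
20 | methyl (13E,15S)-11α,15-bis(tert-butyldimethylsilyloxy)-9-oxoprost-13-en-5-yn-1-oate (5,6-didehydro-PGE2 methyl ester bis-TBS ether) | CCCCC[C@H](O[Si](C)(C)C(C)(C)C)/C=C/[C@H]1[C@H](O[Si](C)(C)C(C)(C)C)CC(=O)[C@@H]1CC#CCCCC(=O)OC | intermediate
21 | PGE2 methyl ester 11,15-bis(tert-butyldimethylsilyl) ether (5Z,13E) | CCCCC[C@H](O[Si](C)(C)C(C)(C)C)/C=C/[C@H]1[C@H](O[Si](C)(C)C(C)(C)C)CC(=O)[C@@H]1C/C=C\CCCC(=O)OC | intermediate
22 | PGE2 methyl ester, methyl (Z)-7-[(1R,2R,3R)-3-hydroxy-2-[(S,E)-3-hydroxyoct-1-enyl]-5-oxocyclopentyl]hept-5-enoate | CCCCC[C@H](O)/C=C/[C@H]1[C@H](O)CC(=O)[C@@H]1C/C=C\CCCC(=O)OC | intermediate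
23 | PGA2 methyl ester, methyl (Z)-7-[(1R,2S)-2-[(S,E)-3-hydroxyoct-1-enyl]-5-oxocyclopent-3-en-1-yl]hept-5-enoate | CCCCC[C@H](O)/C=C/[C@H]1C=CC(=O)[C@@H]1C/C=C\CCCC(=O)OC | intermediate
24 | methyl (Z)-7-[(1R,2S)-2-[(S,E)-3-acetoxyoct-1-enyl]-5-oxocyclopent-3-en-1-yl]hept-5-enoate (CNP0284741.1) | CCCCC[C@@H](/C=C/[C@H]1C=CC(=O)[C@@H]1C/C=C\CCCC(=O)OC)OC(C)=O | target

**Step count and risks**

Total steps: 16. Longest linear sequence: 11 (steps 1–4, then 10–16).

Step 10 (three-component coupling). The enolate can equilibrate and expel the C11 silyloxy group, or the sensitive ynal can be consumed unproductively. The fallback sets out from 9 and 5: the same conjugate addition is run to enolate 17, which is trapped with Me3SiCl/Et3N at −78 °C and isolated as the trimethylsilyl enol ether of the conjugate adduct F5. A Mukaiyama aldol addition of this enol ether to ynal 14 (BF3·OEt2, CH2Cl2, −78 °C) separates the two bond formations and comes back to the route at 18.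

Step 11 (thioacylation, together with the radical reduction that follows it). The acylated β-oxygenated ketone may eliminate to the C7=C8 enynone, and the propargylic radical may give allene. The fallback sets out from alcohol 13 and enolate 17 and avoids a C7 oxygen altogether. Iodination of 13 (I2, PPh3, imidazole, CH2Cl2, 0 °C) gives methyl 7-iodohept-5-ynoate F6. Enolate 17, generated as in step 10, is transmetalated with Ph3SnCl in the presence of HMPA to the O-triphenylstannyl enolate F7, which is C-alkylated by F6 at −30 °C trans to the C12 chain. This comes back to the route at 20.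

Step 3 (enzymatic deacetylation). It is slow, and the β-acetoxy enone can eliminate or partly racemise. The fallback sets out from 2 and exchanges protecting groups before the ketone exists:
- dihydropyran/PPTS gives (1R,4S)-4-(oxan-2-yloxy)cyclopent-2-en-1-yl acetate F1;
- K2CO3/MeOH gives (1R,4S)-4-(oxan-2-yloxy)cyclopent-2-en-1-ol F2;
- TBSCl/imidazole gives tert-butyldimethylsilyl (1R,4S)-4-(oxan-2-yloxy)cyclopent-2-en-1-yl ether F3;
- PPTS/MeOH at rt removes the acetal to give (1S,4R)-4-(tert-butyldimethylsilyloxy)cyclopent-2-en-1-ol F4;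
- Dess–Martin oxidation of F4 comes back to the route at 5.

**Further compounds**

F1 | step 3 | (1R,4S)-4-(oxan-2-yloxy)cyclopent-2-en-1-yl acetate | CC(=O)O[C@H]1C=C[C@@H](OC2CCCCO2)C1
F2 | step 3 | (1R,4S)-4-(oxan-2-yloxy)cyclopent-2-en-1-ol | O[C@H]1C=C[C@@H](OC2CCCCO2)C1
F3 | step 3 | tert-butyldimethylsilyl (1R,4S)-4-(oxan-2-yloxy)cyclopent-2-en-1-yl ether | CC(C)(C)[Si](C)(C)O[C@H]1C=C[C@@H](OC2CCCCO2)C1
F4 | step 3 | (1S,4R)-4-(tert-butyldimethylsilyloxy)cyclopent-2-en-1-ol | CC(C)(C)[Si](C)(C)O[C@H]1C=C[C@@H](O)C1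
F5 | step 10 | trimethylsilyl enol ether (C9 O–SiMe3, C8=C9) of the conjugate adduct | CCCCC[C@H](O[Si](C)(C)C(C)(C)C)/C=C/[C@H]1[C@H](O[Si](C)(C)C(C)(C)C)CC(O[Si](C)(C)C)=C1
F6 | step 11 | methyl 7-iodohept-5-ynoate | COC(=O)CCCC#CCI
F7 | step 11 | O-triphenylstannyl enolate (C9 O–SnPh3, C8=C9) of the conjugate adduct | CCCCC[C@H](O[Si](C)(C)C(C)(C)C)/C=C/[C@H]1[C@H](O[Si](C)(C)C(C)(C)C)CC(O[Sn](c2ccccc2)(c2ccccc2)c2ccccc2)=C1
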